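## The problem

Target 21 is an open-chain diarylheptanoid. A seven-carbon chain carries a 4-hydroxy-3-methoxyphenyl ring on C1, a 4-hydroxy-3,5-dimethoxyphenyl ring on C7 and secondary hydroxyls on C3 and C5. No ring has to be built, because both arenes can be bought. The only stereochemical task is the pair C3/C5, both S and 1,3-anti. Two methylene groups separate each of them from the nearest arene, so nothing in the molecule can direct them except one another. Apart from one methoxy group the molecule is C2-symmetric about C4, so both centres are best set by one reagent-controlled event, and the two chain ends must be told apart later. The free phenols are electron-rich and will not survive ozone, strong oxidants or organometallic bases, so they must be masked and the arenes should enter after any oxidative step. The 1,3-diol is robust, but the β-hydroxy carbonyl compounds on most routes to it eliminate easily. The enabling feature is that C3–C4–C5 with the two oxygens is propane-1,3-diol, with C2 and C6 on its two carbinol carbons, so C2–C3 and C5–C6 can be made by allylating both ends of that diol while the stereocentres arise in the same event.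

## Retrosynthesis

**21 to 19.** Only protecting-group C–O bonds are cut. The phenols are carried as benzyl ethers, which survive Grignard formation and copper catalysis and leave by hydrogenolysis; the saturated chain has no alkene or benzylic C–O bond to suffer. The diol is carried as its acetonide, which leaves with dilute acid. Both removals are run in one telescoped operation through bis-phenol 20.

**19 to 15 and 18; 14 to 10 and 13.** The aryl–C7 and aryl–C1 bonds are cut. Cutting C1–C2 or C6–C7 instead would need benzylic nucleophiles and would put the arenes in place before the chain is finished. Cutting at the ring gives primary sulfonates as electrophiles and the aryl Grignard reagents 13 and 18, made from bromides 12 and 17 (one benzylation each from phenols 11 and 16). The forward reaction must be an sp3–sp2 coupling that leaves the acetonide alone.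

**15 to 14 to 10 to 9.** The two chain ends are differentiated here. Diol 9 is C2-symmetric, so its hydroxyls are homotopic and a single sulfonylation gives one compound, monotosylate 10. The neighbouring choice, a bis-sulfonate coupled with a deficit of the first Grignard reagent, places the statistical event in a C–C bond formation, where double arylation is a dead end. At the tosylation stage over-reaction and under-reaction both give usable material. After the first coupling the free hydroxyl of 14 is tosylated to 15 for the second.

**9 to 7 to 6.** C1 and C7 are traced back to the terminal alkene carbons of diene 6. Oxidative cleavage of both C=C bonds removes one carbon per end and reduction gives the primary alcohols. Acetonide 7 protects the diol through this and the later organometallic steps. The cleavage is done before any electron-rich arene is present. Precursor 6 has nine carbons, two stereocentres and no arene.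

**6 to 1 and 2.** The C3–C4 and C6–C7 bonds of 6 (C2–C3 and C5–C6 of the target) are cut to propane-1,3-diol 1 and two molecules of allyl acetate 2. A stepwise, one-directional build would need protecting-group changes between two separate asymmetric allylations. A stoichiometric allylmetal route would need the unstable 1,3-dialdehyde. The two-directional catalytic allylation from the alcohol level needs neither and reaches both stereocentres from two commodity chemicals in one step. It must give high catalyst control at both ends so that the anti diol dominates the meso one.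

## Roads not taken

**Alternative 1: Prins tetrahydropyran as a stereochemical relay.**
- Cut: C1–C2 and C3–O, with a temporary bond from the C5 oxygen to C1.
- Forward key step: homoallylic alcohol A2 and aryl aldehyde A3 condense under CF3CO2H to an oxocarbenium ion. The alkene closes onto it through a chair and trifluoroacetate caps C3, giving the all-cis tetrahydropyran A1.
- Completion: solvolysis of the esters and hydrogenolysis of the benzylic ring C–O bond would release the anti diol.
- Merits: the C5 centre controls C3 reliably, and the two aryl ends are different from the start, so no statistical step is needed. In that respect it is better than the chosen plan.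
- Weak points: an electron-rich benzylic oxocarbenium ion is prone to oxonia-Cope exchange, which erodes enantiomeric purity and scrambles side chains. The acetate on A3 that tempers this also slows the later benzylic hydrogenolysis. The C1 stereocentre is made only to be destroyed. A2 still needs its own asymmetric allylation, without amplification of enantiomeric purity.
- Comparison: the chosen plan sets both centres in one catalytic step from 1, with the minor enantiomer diverted to a separable meso diol, and has no cationic step on an electron-rich arene.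

**Alternative 2: twofold 1,3-acetate transposition.**
- Cut: the C3–O and C5–O bonds.
- Forward key step: the bis(benzylic allylic acetate) A5 rearranges under PdCl2(MeCN)2 (divalent palladium) through chair-like cyclic acetoxonium intermediates to diacetate A4, with both alkenes moving into conjugation with the arenes.
- Completion: hydrogenation and deacylation.
- Merits: conjugation provides a clear driving force, chirality transfer is suprafacial, and the ends are again differentiated from the outset.
- Weak points: the stereochemical problem is only moved to the two benzylic carbinols of A5, which need two enantioselective operations. A5 has a skipped diene flanked by two electron-rich benzylic allylic acetates; these ionise easily, with loss of configuration, and the doubly allylic methylene invites isomerisation. Hydrogenating A4 risks hydrogenolysis of the allylic acetates.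
- Comparison: longer and more fragile than the chosen plan, which creates the carbinol centres directly where they are needed. Its one real advantage is that the ends are distinguished from the start.

**Alternative 3: C2-symmetric bis-epoxide opened by two aryl dithianes.**
- Cut: C1–C2 and C6–C7.
- Forward key step: bis-epoxide A7 is opened at one terminal carbon by lithiated dithiane A8 and at the other by lithiated dithiane A9, giving bis-dithiane diol A6. By the sequence rule A6 is (2R,4R) as a pentane-2,4-diol, because the dithiane carbons outrank the inner methylene, although its spatial arrangement is that of the target.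
- Completion: Raney nickel (Ni) desulfurisation and debenzylation.
- Merits: counted from A7 this is as short as or shorter than the chosen plan. It excises no carbon and needs no protecting group on the diol.
- Weak points: A7 is volatile and takes several steps including an asymmetric reduction, so the stereocentres are bought and not made. The two identical epoxides pose the same two-ends problem, and here it falls in a C–C bond formation where double opening by A8 is lost material. Removing two dithianes needs a large excess of nickel.
- Comparison: the chosen plan makes both stereocentres catalytically in one step from 1, places the statistical event at monotosylate 10 where nothing is lost, and avoids stoichiometric sulfur and nickel waste. It pays for this with the ozonolysis and the acetonide.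

Key step: step 1

Assumption: the (S) antipode of the bisphosphine Cl,MeO-BIPHEP is taken as the one whose iridium complex gives the (4S,6S) diol; if the sense of induction is the opposite, the (R) ligand is used and nothing else changes.

## Route

Step 1
Reactants: 1 propane-1,3-diol; 2 allyl acetate
Product: 6 (4S,6S)-nona-1,8-diene-4,6-diol, via 3-hydroxypropanal 3 (not isolated), via (3S)-hex-5-ene-1,3-diol 4 (not isolated), via (3S)-3-hydroxyhex-5-enal 5 (not isolated)
Conditions: [Ir(cod)Cl]2 (5 mol%), (S)-Cl,MeO-BIPHEP (10 mol%), 4-chloro-3-nitrobenzoic acid (20 mol%), Cs2CO3 (40 mol%), 2 (10 equiv), 1,4-dioxane, 90 °C, sealed vessel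
Reagents that add atoms: none
Why: This is the iridium-catalysed transfer-hydrogenative carbonyl allylation from the alcohol oxidation level, run in both directions on a 1,3-diol, which is its direct precedent class. The catalyst, a cyclometallated π-allyl C,O-benzoate complex of trivalent iridium carrying the bisphosphine, forms in the flask from [Ir(cod)Cl]2, the ligand, 4-chloro-3-nitrobenzoic acid, Cs2CO3 and 2. Alkoxide exchange with 1 and β-hydride elimination give aldehyde 3 and an iridium hydride; deprotonation leaves monovalent iridium, which adds 2 oxidatively, and the σ-allyl form adds to the bound aldehyde through a closed six-membered chair transition state to give 4, after which the same cycle at the remaining primary alcohol passes through 5 to 6. No ring is closed. Both new stereocentres, C4 and C6 of 6, are set by the chiral bisphosphine on iridium, which fixes the aldehyde face in the chair; the second addition is also catalyst-controlled and overrides the β-hydroxy centre already present, so the anti, C2-symmetric diol should result. Because the minor enantiomer of 4 is carried mainly into the meso diol, the enantiomeric purity of 6 should exceed that of a single allylation, at the cost of some separable meso material. The step needs oxidation of primary in preference to secondary hydroxyl and must never accumulate the unstable 1,3-dialdehyde; each alcohol is dehydrogenated only as an allyl group is delivered, the process being redox-neutral, and the secondary homoallylic alcohols of 4 and 6 are dehydrogenated far more slowly. Both ends of 1 are equivalent primary alcohols, so no regiochemical question arises.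

Step 2
Reactants: 6 (4S,6S)-nona-1,8-diene-4,6-diol
Product: 7 (4S,6S)-2,2-dimethyl-4,6-di(prop-2-en-1-yl)-1,3-dioxane
Conditions: 2,2-dimethoxypropane, PPTS (cat.), CH2Cl2, rt
Reagents that add atoms: 2,2-dimethoxypropane, COC(C)(C)OC
Why: Acid-catalysed transketalisation of a 1,3-diol; no stereocentre is touched. The acetonide protects the diol through ozonolysis and the Grignard steps, and its 13C shifts should allow the anti relationship to be checked.

Step 3
Reactants: 7 (4S,6S)-2,2-dimethyl-4,6-di(prop-2-en-1-yl)-1,3-dioxane
Product: 9 2,2'-[(4S,6S)-2,2-dimethyl-1,3-dioxane-4,6-diyl]di(ethan-1-ol), via acetonide dialdehyde 8 (not isolated)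
Conditions: O3, CH2Cl2/MeOH, −78 °C; then NaBH4, −78 °C to rt
Reagents that add atoms: ozone, [O-][O+]=O
Why: Ozonolysis of both terminal alkenes with reductive work-up; each end loses one carbon and the transient β-alkoxy aldehydes of 8 are reduced before they can eliminate. No arene is present yet and the acetonide is inert; the R descriptors of 8 reflect only a change of substituent priorities.

Step 4
Reactants: 9 2,2'-[(4S,6S)-2,2-dimethyl-1,3-dioxane-4,6-diyl]di(ethan-1-ol)
Product: 10 2-[(4S,6S)-6-(2-hydroxyethyl)-2,2-dimethyl-1,3-dioxan-4-yl]ethyl 4-methylbenzenesulfonate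
Conditions: TsCl (1.05 equiv), Ag2O (1.5 equiv), KI (0.2 equiv), CH2Cl2, 0 °C to rt
Reagents that add atoms: 4-methylbenzenesulfonyl chloride, Cc1ccc(cc1)S(=O)(=O)Cl
Why: Silver-oxide-mediated monotosylation of a symmetrical diol. The hydroxyls of 9 are homotopic, so one sulfonylation gives a single compound; the neutral conditions spare the acetonide, and recovered 9 and any bis-tosylate remain usable.

Step 5
Reactants: 11 4-bromo-2-methoxyphenol
Product: 12 1-(benzyloxy)-4-bromo-2-methoxybenzene
Conditions: BnBr, K2CO3, DMF, rt
Reagents that add atoms: benzyl bromide, BrCc1ccccc1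
Why: Williamson ether synthesis on a phenol; the benzyl ether survives magnesium insertion and copper catalysis.

Step 6
Reactants: 10 2-[(4S,6S)-6-(2-hydroxyethyl)-2,2-dimethyl-1,3-dioxan-4-yl]ethyl 4-methylbenzenesulfonate; 12 1-(benzyloxy)-4-bromo-2-methoxybenzene
Product: 14 2-[(4S,6S)-6-{2-[4-(benzyloxy)-3-methoxyphenyl]ethyl}-2,2-dimethyl-1,3-dioxan-4-yl]ethan-1-ol, via [4-(benzyloxy)-3-methoxyphenyl]magnesium bromide 13 (not isolated)
Conditions: 12 (2.5 equiv), Mg turnings, I2 (cat.), THF, 50 °C; then 10, Li2CuCl4 (5 mol%), THF, −20 °C to rt
Reagents that add atoms: none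
Why: Copper-catalysed cross-coupling of an aryl Grignard reagent with a primary alkyl tosylate forms the aryl–C1 bond. The first equivalent of 13 converts the hydroxyl into a magnesium alkoxide that could reach the tosylate only through an eight-membered ring. The stereocentres are two carbons from the reacting centre.

Step 7
Reactants: 14 2-[(4S,6S)-6-{2-[4-(benzyloxy)-3-methoxyphenyl]ethyl}-2,2-dimethyl-1,3-dioxan-4-yl]ethan-1-ol
Product: 15 2-[(4S,6S)-6-{2-[4-(benzyloxy)-3-methoxyphenyl]ethyl}-2,2-dimethyl-1,3-dioxan-4-yl]ethyl 4-methylbenzenesulfonate
Conditions: TsCl, Et3N, DMAP (cat.), CH2Cl2, 0 °C to rt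
Reagents that add atoms: 4-methylbenzenesulfonyl chloride, Cc1ccc(cc1)S(=O)(=O)Cl
Why: Standard sulfonylation of the single remaining primary alcohol under basic conditions that leave the acetonide and benzyl ether untouched.

Step 8
Reactants: 16 4-bromo-2,6-dimethoxyphenol
Product: 17 2-(benzyloxy)-5-bromo-1,3-dimethoxybenzene
Conditions: BnBr, K2CO3, DMF, 50 °C
Reagents that add atoms: benzyl bromide, BrCc1ccccc1
Why: Williamson ether synthesis; the phenol is flanked by two methoxy groups but is acidic enough to be alkylated on gentle warming.

Step 9
Reactants: 15 2-[(4S,6S)-6-{2-[4-(benzyloxy)-3-methoxyphenyl]ethyl}-2,2-dimethyl-1,3-dioxan-4-yl]ethyl 4-methylbenzenesulfonate; 17 2-(benzyloxy)-5-bromo-1,3-dimethoxybenzene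
Product: 19 (4S,6S)-4-{2-[4-(benzyloxy)-3,5-dimethoxyphenyl]ethyl}-6-{2-[4-(benzyloxy)-3-methoxyphenyl]ethyl}-2,2-dimethyl-1,3-dioxane, via [4-(benzyloxy)-3,5-dimethoxyphenyl]magnesium bromide 18 (not isolated)
Conditions: 17 (1.5 equiv), Mg turnings, I2 (cat.), THF, 50 °C; then 15, Li2CuCl4 (5 mol%), THF, −20 °C to rt
Reagents that add atoms: none
Why: The same copper-catalysed Grignard–tosylate cross-coupling, now forming the aryl–C7 bond on a substrate with no acidic hydrogen; the stereocentres are again remote from the reacting carbon.

Step 10
Reactants: 19 (4S,6S)-4-{2-[4-(benzyloxy)-3,5-dimethoxyphenyl]ethyl}-6-{2-[4-(benzyloxy)-3-methoxyphenyl]ethyl}-2,2-dimethyl-1,3-dioxane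
Product: 21 (3S,5S)-1-(4-hydroxy-3-methoxyphenyl)-7-(4-hydroxy-3,5-dimethoxyphenyl)heptane-3,5-diol, via bis-phenol acetonide 20 (not isolated)
Conditions: H2 (1 atm), 10% Pd/C, MeOH/EtOAc, rt; filter; then 1 M aq. HCl, MeOH, rt
Reagents that add atoms: none
Why: Hydrogenolysis of both aryl benzyl ethers followed by acid hydrolysis of the isopropylidene ketal. The chain has no alkene or benzylic C–O bond for hydrogen to attack, and ketal hydrolysis breaks bonds at the ketal carbon only, so C3 and C5 keep their configuration.

## Compound list

1 | propane-1,3-diol | OCCCO | starting material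
2 | allyl acetate (prop-2-en-1-yl acetate) | C=CCOC(C)=O | starting material
3 | 3-hydroxypropanal | O=CCCO | intermediate (not isolated)
4 | (3S)-hex-5-ene-1,3-diol | C=CC[C@H](O)CCO | intermediate (not isolated)
5 | (3S)-3-hydroxyhex-5-enal | C=CC[C@H](O)CC=O | intermediate (not isolated)
6 | (4S,6S)-nona-1,8-diene-4,6-diol | C=CC[C@H](O)C[C@@H](O)CC=C | intermediate
7 | (4S,6S)-2,2-dimethyl-4,6-di(prop-2-en-1-yl)-1,3-dioxane | C=CC[C@H]1C[C@H](CC=C)OC(C)(C)O1 | intermediate
8 | 2,2'-[(4R,6R)-2,2-dimethyl-1,3-dioxane-4,6-diyl]diacetaldehyde | O=CC[C@H]1C[C@H](CC=O)OC(C)(C)O1 | intermediate (not isolated)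
9 | 2,2'-[(4S,6S)-2,2-dimethyl-1,3-dioxane-4,6-diyl]di(ethan-1-ol) | OCC[C@H]1C[C@H](CCO)OC(C)(C)O1 | intermediate
10 | 2-[(4S,6S)-6-(2-hydroxyethyl)-2,2-dimethyl-1,3-dioxan-4-yl]ethyl 4-methylbenzenesulfonate | Cc1ccc(cc1)S(=O)(=O)OCC[C@H]1C[C@H](CCO)OC(C)(C)O1 | intermediate
11 | 4-bromo-2-methoxyphenol | COc1cc(Br)ccc1O | starting material
12 | 1-(benzyloxy)-4-bromo-2-methoxybenzene | COc1cc(Br)ccc1OCc1ccccc1 | intermediate
13 | [4-(benzyloxy)-3-methoxyphenyl]magnesium bromide | COc1cc([Mg]Br)ccc1OCc1ccccc1 | intermediate (not isolated)
14 | 2-[(4S,6S)-6-{2-[4-(benzyloxy)-3-methoxyphenyl]ethyl}-2,2-dimethyl-1,3-dioxan-4-yl]ethan-1-ol | COc1cc(CC[C@H]2C[C@H](CCO)OC(C)(C)O2)ccc1OCc1ccccc1 | intermediate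
15 | 2-[(4S,6S)-6-{2-[4-(benzyloxy)-3-methoxyphenyl]ethyl}-2,2-dimethyl-1,3-dioxan-4-yl]ethyl 4-methylbenzenesulfonate | COc1cc(CC[C@H]2C[C@H](CCOS(=O)(=O)c3ccc(C)cc3)OC(C)(C)O2)ccc1OCc1ccccc1 | intermediate
16 | 4-bromo-2,6-dimethoxyphenol | COc1cc(Br)cc(OC)c1O | starting material
17 | 2-(benzyloxy)-5-bromo-1,3-dimethoxybenzene | COc1cc(Br)cc(OC)c1OCc1ccccc1 | intermediate
18 | [4-(benzyloxy)-3,5-dimethoxyphenyl]magnesium bromide | COc1cc([Mg]Br)cc(OC)c1OCc1ccccc1 | intermediate (not isolated)
19 | (4S,6S)-4-{2-[4-(benzyloxy)-3,5-dimethoxyphenyl]ethyl}-6-{2-[4-(benzyloxy)-3-methoxyphenyl]ethyl}-2,2-dimethyl-1,3-dioxane | COc1cc(CC[C@H]2C[C@H](CCc3cc(OC)c(OCc4ccccc4)c(OC)c3)OC(C)(C)O2)ccc1OCc1ccccc1 | intermediate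
20 | 4-(2-{(4S,6S)-6-[2-(4-hydroxy-3-methoxyphenyl)ethyl]-2,2-dimethyl-1,3-dioxan-4-yl}ethyl)-2,6-dimethoxyphenol | COc1cc(CC[C@H]2C[C@H](CCc3cc(OC)c(O)c(OC)c3)OC(C)(C)O2)ccc1O | intermediate (not isolated)
21 | (3S,5S)-1-(4-hydroxy-3-methoxyphenyl)-7-(4-hydroxy-3,5-dimethoxyphenyl)heptane-3,5-diol | COc1cc(CC[C@H](O)C[C@@H](O)CCc2cc(OC)c(O)c(OC)c2)ccc1O | target

## Step count and risks

Total: 10 steps. Longest linear sequence: 8 steps (steps 1, 2, 3, 4, 6, 7, 9 and 10); steps 5 and 8 prepare the two aryl bromides.

**Step 1 (key step).** The second allylation may lag behind the first, so that the mono-adduct accumulates. The catalyst may also fail to override the first-formed centre, which diverts material to the meso diol. The small, water-soluble diol is easily lost on work-up. Fallback, from 4 back to 6: the reaction is stopped at the mono-adduct stage and 4 is isolated. With 4-methoxybenzaldehyde dimethyl acetal and PPTS it gives the cis acetal (2R,4S)-2-(4-methoxyphenyl)-4-(prop-2-en-1-yl)-1,3-dioxane F1. i-Bu2AlH opens this at the less hindered oxygen to (3S)-3-[(4-methoxyphenyl)methoxy]hex-5-en-1-ol F2. Dess–Martin oxidation gives (3S)-3-[(4-methoxyphenyl)methoxy]hex-5-enal F3. Chelation-controlled addition of allyltributylstannane with MgBr2·OEt2 gives the 1,3-anti product (4S,6S)-6-[(4-methoxyphenyl)methoxy]nona-1,8-dien-4-ol F4, and DDQ removes the 4-methoxybenzyl group to return 6. The second stereocentre is then set by substrate control through a six-membered chelate and not by the catalyst.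

**Step 4.** The two hydroxyls are far apart, so the first sulfonylation may hardly slow the second, and the product distribution may drift towards a statistical mixture of diol, mono- and bis-tosylate. Fallback, from 9 to 15: 9 is converted with excess TsCl and pyridine into [(4S,6S)-2,2-dimethyl-1,3-dioxane-4,6-diyl]di(ethane-2,1-diyl) bis(4-methylbenzenesulfonate) F5. The first copper-catalysed coupling is then run with a deficit of Grignard reagent 13, so that the mono-arylated tosylate 15 forms directly and unreacted F5 is recovered. Steps 6 and 7 are bypassed.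

**Step 6.** Bromide from the Schlenk equilibrium may displace the tosylate faster than copper couples it, copper may homocouple the electron-rich aryl Grignard reagent, and the magnesium alkoxide may aggregate and slow the reaction. Fallback, from 10 to 14: a Finkelstein reaction (NaI, acetone) gives 2-[(4S,6R)-6-(2-iodoethyl)-2,2-dimethyl-1,3-dioxan-4-yl]ethan-1-ol F6. A nickel-catalysed reductive cross-electrophile coupling of F6 with aryl bromide 12 (NiI2, 4,4'-di-tert-butyl-2,2'-bipyridine, Zn dust, DMA) then gives 14. This tolerates the free hydroxyl and needs no Grignard reagent.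

**Step 9.** The same competition between halide exchange, homocoupling and cross-coupling applies, now with the more hindered and more electron-rich syringyl Grignard reagent, whose formation may also be sluggish. Fallback, from 15 to 19, with the polarity reversed: NaI in acetone gives (4S,6R)-4-{2-[4-(benzyloxy)-3-methoxyphenyl]ethyl}-6-(2-iodoethyl)-2,2-dimethyl-1,3-dioxane F7. Zinc insertion (Zn dust, LiCl, THF) gives (2-{(4R,6S)-6-[2-(4-(benzyloxy)-3-methoxyphenyl)ethyl]-2,2-dimethyl-1,3-dioxan-4-yl}ethyl)zinc iodide F8. Negishi coupling of F8 with aryl bromide 17 (Pd(OAc)2, SPhos, THF) gives 19.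

## Further compounds

F1 | step 1 | (2R,4S)-2-(4-methoxyphenyl)-4-(prop-2-en-1-yl)-1,3-dioxane | C=CC[C@H]1CCO[C@@H](c2ccc(OC)cc2)O1
F2 | step 1 | (3S)-3-[(4-methoxyphenyl)methoxy]hex-5-en-1-ol | C=CC[C@H](OCc1ccc(OC)cc1)CCO
F3 | step 1 | (3S)-3-[(4-methoxyphenyl)methoxy]hex-5-enal | C=CC[C@H](OCc1ccc(OC)cc1)CC=O
F4 | step 1 | (4S,6S)-6-[(4-methoxyphenyl)methoxy]nona-1,8-dien-4-ol | C=CC[C@H](OCc1ccc(OC)cc1)C[C@@H](O)CC=C
F5 | step 4 | [(4S,6S)-2,2-dimethyl-1,3-dioxane-4,6-diyl]di(ethane-2,1-diyl) bis(4-methylbenzenesulfonate) | Cc1ccc(cc1)S(=O)(=O)OCC[C@H]1C[C@H](CCOS(=O)(=O)c2ccc(C)cc2)OC(C)(C)O1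
F6 | step 6 | 2-[(4S,6R)-6-(2-iodoethyl)-2,2-dimethyl-1,3-dioxan-4-yl]ethan-1-ol | OCC[C@H]1C[C@H](CCI)OC(C)(C)O1
F7 | step 9 | (4S,6R)-4-{2-[4-(benzyloxy)-3-methoxyphenyl]ethyl}-6-(2-iodoethyl)-2,2-dimethyl-1,3-dioxane | COc1cc(CC[C@H]2C[C@H](CCI)OC(C)(C)O2)ccc1OCc1ccccc1
F8 | step 9 | (2-{(4R,6S)-6-[2-(4-(benzyloxy)-3-methoxyphenyl)ethyl]-2,2-dimethyl-1,3-dioxan-4-yl}ethyl)zinc iodide | COc1cc(CC[C@H]2C[C@H](CC[Zn]I)OC(C)(C)O2)ccc1OCc1ccccc1
A1 | alternative 1 | (2S,4R,6S)-2-[4-(acetyloxy)-3-methoxyphenyl]-6-{2-[4-(benzyloxy)-3,5-dimethoxyphenyl]ethyl}oxan-4-yl trifluoroacetate | O1[C@H](c2ccc(OC(C)=O)c(OC)c2)C[C@H](OC(=O)C(F)(F)F)C[C@@H]1CCc1cc(OC)c(OCc2ccccc2)c(OC)c1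
A2 | alternative 1 | (3S)-1-[4-(benzyloxy)-3,5-dimethoxyphenyl]hex-5-en-3-ol | C=CC[C@@H](O)CCc1cc(OC)c(OCc2ccccc2)c(OC)c1
A3 | alternative 1 | 4-formyl-2-methoxyphenyl acetate | CC(=O)Oc1ccc(C=O)cc1OC
A4 | alternative 2 | (1E,3R,5R,6E)-7-[4-(2,2-dimethylpropanoyloxy)-3,5-dimethoxyphenyl]-1-[4-(2,2-dimethylpropanoyloxy)-3-methoxyphenyl]hepta-1,6-diene-3,5-diyl diacetate | COc1cc(/C=C/[C@H](OC(C)=O)C[C@@H](OC(C)=O)/C=C/c2cc(OC)c(OC(=O)C(C)(C)C)c(OC)c2)ccc1OC(=O)C(C)(C)C
A5 | alternative 2 | (1R,2E,5E,7R)-7-[4-(2,2-dimethylpropanoyloxy)-3,5-dimethoxyphenyl]-1-[4-(2,2-dimethylpropanoyloxy)-3-methoxyphenyl]hepta-2,5-diene-1,7-diyl diacetate | COc1cc([C@H](OC(C)=O)/C=C/C/C=C/[C@@H](OC(C)=O)c2cc(OC)c(OC(=O)C(C)(C)C)c(OC)c2)ccc1OC(=O)C(C)(C)C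
A6 | alternative 3 | (2R,4R)-1-{2-[4-(benzyloxy)-3-methoxyphenyl]-1,3-dithian-2-yl}-5-{2-[4-(benzyloxy)-3,5-dimethoxyphenyl]-1,3-dithian-2-yl}pentane-2,4-diol | COc1cc(C2(C[C@H](O)C[C@@H](O)CC3(c4cc(OC)c(OCc5ccccc5)c(OC)c4)SCCCS3)SCCCS2)ccc1OCc1ccccc1
A7 | alternative 3 | (2R,2'R)-2,2'-methylenebis(oxirane) | C1[C@H](O1)C[C@@H]1CO1
A8 | alternative 3 | 2-[4-(benzyloxy)-3-methoxyphenyl]-1,3-dithiane | COc1cc(C2SCCCS2)ccc1OCc1ccccc1
A9 | alternative 3 | 2-[4-(benzyloxy)-3,5-dimethoxyphenyl]-1,3-dithiane | COc1cc(C2SCCCS2)cc(OC)c1OCc1ccccc1
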